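**Retrosynthetic overview**
- The target, epicatechin 3-O-gallate-(4β→8)-epigallocatechin 3-O-gallate-(4β→8)-catechin 3-O-gallate, comes from global hydrogenolysis of its docosa-O-benzyl ether. The rings of the middle and lower units are bought with (−)-epigallocatechin and (+)-catechin.
- The lower interflavan bond is made first: DDQ activation of C4 of benzylated epigallocatechin, galloylation, then TMSOTf coupling with benzylated catechin gallate.
- The pyran ring of the upper unit is built last, by closing its C2–C3 bond. C3 of a (Z)-enol gallate (C3=C4 on the A ring) attacks an O-aryl oxocarbenium ion (O1=C2, from the A-ring phenol and the B-ring aldehyde acetal); the C4 cation so formed is then arylated by C8 of the dimer.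
- Enabling feature: the phloroglucinol A ring of the upper unit. O1, O5 and O7 are ortho/para to C4a, so C4 is a stabilised benzylic cation terminus. This makes the oxygen-bearing C3 the nucleophilic alkene carbon and makes the cyclised product the flavan-4-yl cation that ring D of the middle unit captures.
- Stereocentres: the five of the middle and lower units are bought or relayed (4β); C2 of the upper unit is set by a chiral acid, C3 by the alkene geometry, C4 by the C3 gallate.

Key step: step 13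

Remark: the upper unit is read as 2R,3R,4R, the middle unit as 2R,3R with its 4β bond trans to the gallate, and the lower unit as 2R,3S; the antipode of the chiral acid in step 13 is the one that gives the 2R series, to be fixed in a test run with both antipodes.

**Route**

Step 1
Reactants: 1 (−)-epigallocatechin
Product: 2 5,7,3′,4′,5′-penta-O-benzyl-(−)-epigallocatechin
Conditions: BnBr, K2CO3, DMF, 0 °C → rt, Ar
Reagents that add atoms: benzyl bromide, BrCc1ccccc1
Why: Williamson etherification of the five phenols under carbonate conditions should leave the secondary 3-OH and both stereocentres untouched.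

Step 2
Reactants: 2 5,7,3′,4′,5′-penta-O-benzyl-(−)-epigallocatechin
Product: 3 5,7,3′,4′,5′-penta-O-benzyl-4β-(2-ethoxyethoxy)-(−)-epigallocatechin
Conditions: DDQ, 2-ethoxyethanol, CH2Cl2, rt
Reagents that add atoms: 2-ethoxyethanol, CCOCCO
Why: DDQ benzylic oxidation (hydride abstraction at C4, assisted by the 5,7-dialkoxy A ring) gives the flavan-4-yl cation, which the alcohol should trap trans to the axial 3-OH (4β).

Step 3
Reactants: 3 5,7,3′,4′,5′-penta-O-benzyl-4β-(2-ethoxyethoxy)-(−)-epigallocatechin; 4 3,4,5-tris(benzyloxy)benzoic acid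
Product: 5 5,7,3′,4′,5′-penta-O-benzyl-4β-(2-ethoxyethoxy)-(−)-epigallocatechin 3-O-[3,4,5-tris(benzyloxy)benzoate]
Conditions: DCC, DMAP, CH2Cl2, rt
Reagents that add atoms: none
Why: Steglich esterification of the secondary alcohol; no stereocentre is involved.

Step 4
Reactants: 6 (+)-catechin
Product: 7 5,7,3′,4′-tetra-O-benzyl-(+)-catechin
Conditions: BnBr, K2CO3, DMF, 0 °C → rt, Ar
Reagents that add atoms: benzyl bromide, BrCc1ccccc1
Why: Williamson etherification of the four phenols; the 3-OH stays free.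

Step 5
Reactants: 7 5,7,3′,4′-tetra-O-benzyl-(+)-catechin; 4 3,4,5-tris(benzyloxy)benzoic acid
Product: 8 5,7,3′,4′-tetra-O-benzyl-(+)-catechin 3-O-[3,4,5-tris(benzyloxy)benzoate]
Conditions: DCC, DMAP, CH2Cl2, rt
Reagents that add atoms: none
Why: Steglich esterification of the equatorial 3-OH.

Step 6
Reactants: 5 galloylated 4β-(2-ethoxyethoxy) electrophile; 8 benzylated catechin gallate (3 equiv, excess recovered)
Product: 9 pentadeca-O-benzyl dimer: perbenzylated epigallocatechin 3-O-gallate-(4β→8)-catechin 3-O-gallate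
Conditions: TMSOTf (cat.), CH2Cl2, −78 °C
Reagents that add atoms: none
Why: Lewis-acid ionisation of the 4-alkoxy group followed by Friedel–Crafts arylation (the standard proanthocyanidin coupling); the most nucleophilic C8 of 8 should attack anti to the 3-O-galloyl group, giving the 4β (3,4-trans) bond.

Step 7
Reactants: 10 2,4,6-trihydroxybenzaldehyde
Product: 11 4,6-bis(benzyloxy)-2-hydroxybenzaldehyde
Conditions: BnBr (2 equiv), K2CO3, DMF, rt
Reagents that add atoms: benzyl bromide, BrCc1ccccc1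
Why: Williamson etherification stops at the dibenzyl ether because the last ortho-OH is tied up in a hydrogen bond to the formyl group.

Step 8
Reactants: 11 4,6-bis(benzyloxy)-2-hydroxybenzaldehyde
Product: 12 2,4-bis(benzyloxy)-6-(triisopropylsilyloxy)benzaldehyde
Conditions: TIPSCl, imidazole, DMF, rt
Reagents that add atoms: triisopropylsilyl chloride, CC(C)[Si](Cl)(C(C)C)C(C)C
Why: silylation of the phenol; the bulky TIPS group is chosen so that it does not migrate to the alkoxide formed in step 9.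

Step 9
Reactants: 12 2,4-bis(benzyloxy)-6-(triisopropylsilyloxy)benzaldehyde
Product: 13 [3,5-bis(benzyloxy)-2-ethynylphenoxy]triisopropylsilane
Conditions: TMSCHN2, n-BuLi, THF, −78 °C → rt
Reagents that add atoms: trimethylsilyldiazomethane, C[Si](C)(C)C=[N+]=[N-]
Why: Colvin rearrangement: addition of lithiated TMS-diazomethane, Peterson elimination and 1,2-shift in the alkylidene carbene give the terminal aryl alkyne.

Step 10
Reactants: 13 [3,5-bis(benzyloxy)-2-ethynylphenoxy]triisopropylsilane; 4 3,4,5-tris(benzyloxy)benzoic acid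
Product: 14 (Z)-2-[2,4-bis(benzyloxy)-6-(triisopropylsilyloxy)phenyl]ethenyl 3,4,5-tris(benzyloxy)benzoate
Conditions: [Ru(methallyl)2(dppb)] (cat.), toluene, 60 °C
Reagents that add atoms: none
Why: ruthenium-catalysed anti-Markovnikov addition of a carboxylic acid to a terminal alkyne through a Ru-vinylidene, which should give the (Z)-enol ester; the silyl group blocks cyclisation of the phenol to a benzofuran.

Step 11
Reactants: 14 (Z)-enol gallate silyl ether
Product: 15 (Z)-2-[2,4-bis(benzyloxy)-6-hydroxyphenyl]ethenyl 3,4,5-tris(benzyloxy)benzoate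
Conditions: HF·pyridine, pyridine, THF, 0 °C; used at once
Reagents that add atoms: none
Why: fluoride desilylation in an acidic medium keeps the liberated phenol protonated, so no phenoxide should form that could take the galloyl group from the enol oxygen.

Step 12
Reactants: 16 3,4-bis(benzyloxy)benzaldehyde
Product: 17 1,2-bis(benzyloxy)-4-(dimethoxymethyl)benzene
Conditions: HC(OMe)3, p-TsOH (cat.), rt; Et3N quench
Reagents that add atoms: trimethyl orthoformate, COC(OC)OC
Why: acid-catalysed acetalisation driven by the orthoformate.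

Step 13
Reactants: 15 (Z)-enol gallate phenol; 17 B-ring dimethyl acetal; 9 pentadeca-O-benzyl dimer
Product: 20 docosa-O-benzyl trimer (perbenzylated epicatechin 3-O-gallate-(4β→8)-epigallocatechin 3-O-gallate-(4β→8)-catechin 3-O-gallate), via mixed aryl methyl acetal 18 (not isolated), via 4β-methoxyflavan gallate 19 (not isolated)
Conditions: chiral IDPi Brønsted acid (5 mol %), CH2Cl2 (dilute), −40 °C; then 9 (1.5 equiv), TMSOTf (cat.), −78 → −40 °C, one pot
Reagents that add atoms: none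
Why: Proposed new method: the chiral acid exchanges one methoxy group of 17 for the phenol of 15 (18) and ionises 18 to the (E)-O-aryl oxocarbenium ion, paired with the confined IDPi anion; C3 of the (Z)-enol gallate attacks C2 in a 6-endo-trig cation–olefin (Prins-type) closure of the pyran ring, the released methanol holds the flavan-4-yl cation as 19, and TMSOTf then re-ionises 19 for capture by C8 of 9. The closest known reactions are the confined-acid-catalysed asymmetric Prins cyclisation and oxa-Pictet–Spengler reaction of oxocarbenium ions for the ring closure, and the Lewis-acid 4→8 arylation of 4-alkoxyflavan-3-yl gallates for the second stage, which is established. C2 should be set by the catalyst through face selection at the oxocarbenium carbon; C3 follows from the alkene geometry, because in a sofa-like transition state the aryl group of the E-oxocarbenium is pseudo-equatorial and the Z-oxygen substituent becomes pseudo-axial (2,3-cis). C4 is set by the substrate: the arene enters anti to the axial 3-O-galloyl group, which also shields the α-face by acyloxonium participation (3,4-trans, 4β). The step needs 6-endo over 5-exo closure and attack through the oxygen-bearing carbon; both are secured because only the C2–C3 bond leaves the charge on C4, ortho/para to O1, O5 and O7, while the acyl group weakens the directing power of the enol oxygen. It also needs C8 selectivity in 9, which follows the usual preference of the upper unit of a 4→8 dimer; any cation of the wrong enantiomeric series ends as a diastereomer of 20, separable by chromatography.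

Step 14
Reactants: 20 docosa-O-benzyl trimer
Product: 21 epicatechin 3-O-gallate-(4β→8)-epigallocatechin 3-O-gallate-(4β→8)-catechin 3-O-gallate (target)
Conditions: H2 (1 atm), Pd(OH)2/C, THF/MeOH/H2O, rt; Sephadex LH-20
Reagents that add atoms: none
Why: hydrogenolysis of the 22 aryl benzyl ethers; the esters, the interflavan bonds and all stereocentres should be untouched under these neutral conditions.

**Compound list**
1 | (−)-epigallocatechin | O[C@@H]1Cc2c(O)cc(O)cc2O[C@@H]1c1cc(O)c(O)c(O)c1 | starting material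
2 | 5,7,3′,4′,5′-penta-O-benzyl-(−)-epigallocatechin | O[C@@H]1Cc2c(OCc9ccccc9)cc(OCc9ccccc9)cc2O[C@@H]1c1cc(OCc9ccccc9)c(OCc9ccccc9)c(OCc9ccccc9)c1 | intermediate
3 | 5,7,3′,4′,5′-penta-O-benzyl-4β-(2-ethoxyethoxy)-(−)-epigallocatechin (2,3-cis-3,4-trans) | O[C@@H]1[C@@H](OCCOCC)c2c(OCc9ccccc9)cc(OCc9ccccc9)cc2O[C@@H]1c1cc(OCc9ccccc9)c(OCc9ccccc9)c(OCc9ccccc9)c1 | intermediate
4 | 3,4,5-tris(benzyloxy)benzoic acid | OC(=O)c1cc(OCc9ccccc9)c(OCc9ccccc9)c(OCc9ccccc9)c1 | starting material
5 | 3-O-[3,4,5-tris(benzyloxy)benzoate] of 3 | O=C(O[C@@H]1[C@@H](OCCOCC)c2c(OCc9ccccc9)cc(OCc9ccccc9)cc2O[C@@H]1c1cc(OCc9ccccc9)c(OCc9ccccc9)c(OCc9ccccc9)c1)c1cc(OCc9ccccc9)c(OCc9ccccc9)c(OCc9ccccc9)c1 | intermediate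
6 | (+)-catechin | O[C@H]1Cc2c(O)cc(O)cc2O[C@@H]1c1ccc(O)c(O)c1 | starting material
7 | 5,7,3′,4′-tetra-O-benzyl-(+)-catechin | O[C@H]1Cc2c(OCc9ccccc9)cc(OCc9ccccc9)cc2O[C@@H]1c1ccc(OCc9ccccc9)c(OCc9ccccc9)c1 | intermediate
8 | 5,7,3′,4′-tetra-O-benzyl-(+)-catechin 3-O-[3,4,5-tris(benzyloxy)benzoate] | O=C(O[C@H]1Cc2c(OCc9ccccc9)cc(OCc9ccccc9)cc2O[C@@H]1c1ccc(OCc9ccccc9)c(OCc9ccccc9)c1)c1cc(OCc9ccccc9)c(OCc9ccccc9)c(OCc9ccccc9)c1 | intermediate
9 | pentadeca-O-benzyl epigallocatechin 3-O-gallate-(4β→8)-catechin 3-O-gallate | O=C(O[C@@H]1[C@@H](c2c(OCc9ccccc9)cc(OCc9ccccc9)c3c2O[C@H](c2ccc(OCc9ccccc9)c(OCc9ccccc9)c2)[C@@H](OC(=O)c2cc(OCc9ccccc9)c(OCc9ccccc9)c(OCc9ccccc9)c2)C3)c2c(OCc9ccccc9)cc(OCc9ccccc9)cc2O[C@@H]1c1cc(OCc9ccccc9)c(OCc9ccccc9)c(OCc9ccccc9)c1)c1cc(OCc9ccccc9)c(OCc9ccccc9)c(OCc9ccccc9)c1 | intermediate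
10 | 2,4,6-trihydroxybenzaldehyde | O=Cc1c(O)cc(O)cc1O | starting material
11 | 4,6-bis(benzyloxy)-2-hydroxybenzaldehyde | O=Cc1c(O)cc(OCc9ccccc9)cc1OCc9ccccc9 | intermediate
12 | 2,4-bis(benzyloxy)-6-(triisopropylsilyloxy)benzaldehyde | O=Cc1c(O[Si](C(C)C)(C(C)C)C(C)C)cc(OCc9ccccc9)cc1OCc9ccccc9 | intermediate
13 | [3,5-bis(benzyloxy)-2-ethynylphenoxy]triisopropylsilane | C#Cc1c(O[Si](C(C)C)(C(C)C)C(C)C)cc(OCc9ccccc9)cc1OCc9ccccc9 | intermediate
14 | (Z)-2-[2,4-bis(benzyloxy)-6-(triisopropylsilyloxy)phenyl]ethenyl 3,4,5-tris(benzyloxy)benzoate | O=C(O/C=C\c1c(O[Si](C(C)C)(C(C)C)C(C)C)cc(OCc9ccccc9)cc1OCc9ccccc9)c1cc(OCc9ccccc9)c(OCc9ccccc9)c(OCc9ccccc9)c1 | intermediate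
15 | (Z)-2-[2,4-bis(benzyloxy)-6-hydroxyphenyl]ethenyl 3,4,5-tris(benzyloxy)benzoate | O=C(O/C=C\c1c(O)cc(OCc9ccccc9)cc1OCc9ccccc9)c1cc(OCc9ccccc9)c(OCc9ccccc9)c(OCc9ccccc9)c1 | intermediate
16 | 3,4-bis(benzyloxy)benzaldehyde | O=Cc1ccc(OCc9ccccc9)c(OCc9ccccc9)c1 | starting material
17 | 1,2-bis(benzyloxy)-4-(dimethoxymethyl)benzene | COC(OC)c1ccc(OCc9ccccc9)c(OCc9ccccc9)c1 | intermediate
18 | mixed acetal: (Z)-2-{2,4-bis(benzyloxy)-6-[(3,4-bis(benzyloxy)phenyl)(methoxy)methoxy]phenyl}ethenyl 3,4,5-tris(benzyloxy)benzoate (both acetal epimers) | COC(Oc1cc(OCc9ccccc9)cc(OCc9ccccc9)c1/C=C\OC(=O)c1cc(OCc9ccccc9)c(OCc9ccccc9)c(OCc9ccccc9)c1)c1ccc(OCc9ccccc9)c(OCc9ccccc9)c1 | intermediate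
19 | 5,7,3′,4′-tetra-O-benzyl-4β-methoxy-(−)-epicatechin 3-O-[3,4,5-tris(benzyloxy)benzoate] (2,3-cis-3,4-trans) | CO[C@H]1c2c(OCc9ccccc9)cc(OCc9ccccc9)cc2O[C@H](c2ccc(OCc9ccccc9)c(OCc9ccccc9)c2)[C@@H]1OC(=O)c1cc(OCc9ccccc9)c(OCc9ccccc9)c(OCc9ccccc9)c1 | intermediate
20 | docosa-O-benzyl epicatechin 3-O-gallate-(4β→8)-epigallocatechin 3-O-gallate-(4β→8)-catechin 3-O-gallate | O=C(O[C@@H]1[C@@H](c2c(OCc9ccccc9)cc(OCc9ccccc9)c3c2O[C@H](c2ccc(OCc9ccccc9)c(OCc9ccccc9)c2)[C@@H](OC(=O)c2cc(OCc9ccccc9)c(OCc9ccccc9)c(OCc9ccccc9)c2)C3)c2c(OCc9ccccc9)cc(OCc9ccccc9)c([C@H]3c4c(OCc9ccccc9)cc(OCc9ccccc9)cc4O[C@H](c4ccc(OCc9ccccc9)c(OCc9ccccc9)c4)[C@@H]3OC(=O)c3cc(OCc9ccccc9)c(OCc9ccccc9)c(OCc9ccccc9)c3)c2O[C@@H]1c1cc(OCc9ccccc9)c(OCc9ccccc9)c(OCc9ccccc9)c1)c1cc(OCc9ccccc9)c(OCc9ccccc9)c(OCc9ccccc9)c1 | intermediate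
21 | epicatechin 3-O-gallate-(4β→8)-epigallocatechin 3-O-gallate-(4β→8)-catechin 3-O-gallate (CNP0321910.1) | O=C(O[C@@H]1[C@@H](c2c(O)cc(O)c3c2O[C@H](c2ccc(O)c(O)c2)[C@@H](OC(=O)c2cc(O)c(O)c(O)c2)C3)c2c(O)cc(O)c([C@H]3c4c(O)cc(O)cc4O[C@H](c4ccc(O)c(O)c4)[C@@H]3OC(=O)c3cc(O)c(O)c(O)c3)c2O[C@@H]1c1cc(O)c(O)c(O)c1)c1cc(O)c(O)c(O)c1 | target

**Step count**
Total: 14 steps. Longest linear sequence: 7 steps (steps 7, 8, 9, 10, 11, 13, 14, from 2,4,6-trihydroxybenzaldehyde).

**Steps most likely to fail**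

Step 13 (proposed new method). Three processes may defeat it: poor enantiofacial control at the oxocarbenium ion, C-protonation of the electron-rich styrene by the strong acid before acetal exchange, and loss of the C4 cation by elimination to a flav-3-ene. The fallback takes the upper unit from the chiral pool by known chemistry. (−)-Epicatechin is benzylated (BnBr, K2CO3, DMF) to 5,7,3′,4′-tetra-O-benzyl-(−)-epicatechin F1. Oxidation at C4 (DDQ, 2-ethoxyethanol, CH2Cl2) gives 5,7,3′,4′-tetra-O-benzyl-4β-(2-ethoxyethoxy)-(−)-epicatechin F2. Esterification with 4 (DCC, DMAP) gives its 3-O-[3,4,5-tris(benzyloxy)benzoate] F3. F3 is coupled with dimer 9 (TMSOTf, CH2Cl2, −78 °C). This fallback sets out from 9 and comes back to the route at 20.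

Step 10. Geometric or regiochemical leakage (E-isomer or Markovnikov ester) is possible with the di-ortho-substituted aryl alkyne, and the vinylidene pathway may be slow. The fallback fixes the alkene geometry before the C–O bond is made. Aldehyde 12 undergoes Stork–Zhao olefination ((iodomethyl)triphenylphosphonium iodide, NaHMDS, THF/DMPU, −78 °C) to (Z)-[3,5-bis(benzyloxy)-2-(2-iodoethenyl)phenoxy]triisopropylsilane F4. F4 is coupled with the caesium carboxylate of 4 in a copper(I)-mediated Ullmann-type vinyl C–O coupling (CuI, 1,10-phenanthroline, Cs2CO3, toluene, 80 °C), which should retain the alkene geometry. This fallback sets out from 12 and comes back at 14.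

Step 6. With ester groups on both partners, ionisation at C4 is retarded and self-condensation of the electrophile or attack through C6 may compete. The fallback couples the partners before esterification. The free alcohols 3 and 7 (7 in excess) are coupled with TMSOTf at −78 °C to the decabenzyl diol, 5,7,3′,4′,5′-penta-O-benzylepigallocatechin-(4β→8)-5,7,3′,4′-tetra-O-benzylcatechin F5. Both secondary alcohols of F5 are then esterified with 4 (DCC, DMAP, CH2Cl2). This fallback sets out from 3 and 7 and comes back at 9.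

**Further compounds**
F1 | step 13 | 5,7,3′,4′-tetra-O-benzyl-(−)-epicatechin | O[C@@H]1Cc2c(OCc9ccccc9)cc(OCc9ccccc9)cc2O[C@@H]1c1ccc(OCc9ccccc9)c(OCc9ccccc9)c1
F2 | step 13 | 5,7,3′,4′-tetra-O-benzyl-4β-(2-ethoxyethoxy)-(−)-epicatechin | O[C@@H]1[C@@H](OCCOCC)c2c(OCc9ccccc9)cc(OCc9ccccc9)cc2O[C@@H]1c1ccc(OCc9ccccc9)c(OCc9ccccc9)c1
F3 | step 13 | 5,7,3′,4′-tetra-O-benzyl-4β-(2-ethoxyethoxy)-(−)-epicatechin 3-O-[3,4,5-tris(benzyloxy)benzoate] | O=C(O[C@@H]1[C@@H](OCCOCC)c2c(OCc9ccccc9)cc(OCc9ccccc9)cc2O[C@@H]1c1ccc(OCc9ccccc9)c(OCc9ccccc9)c1)c1cc(OCc9ccccc9)c(OCc9ccccc9)c(OCc9ccccc9)c1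
F4 | step 10 | (Z)-[3,5-bis(benzyloxy)-2-(2-iodoethenyl)phenoxy]triisopropylsilane | I/C=C\c1c(O[Si](C(C)C)(C(C)C)C(C)C)cc(OCc9ccccc9)cc1OCc9ccccc9
F5 | step 6 | 5,7,3′,4′,5′-penta-O-benzylepigallocatechin-(4β→8)-5,7,3′,4′-tetra-O-benzylcatechin (3,3″-diol) | O[C@@H]1[C@@H](c2c(OCc9ccccc9)cc(OCc9ccccc9)c3c2O[C@H](c2ccc(OCc9ccccc9)c(OCc9ccccc9)c2)[C@@H](O)C3)c2c(OCc9ccccc9)cc(OCc9ccccc9)cc2O[C@@H]1c1cc(OCc9ccccc9)c(OCc9ccccc9)c(OCc9ccccc9)c1
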